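**Plan**
- Cuts: flavone ring C at O1–C2 and C2–C3 (back to a 2'-hydroxychalcone) and at C2–C1' (formyl carbon placed on an aryl bromide). The dioxane ring is cut at O4'–C8'' (key cut) and at O3'–C3'. The remaining cuts are C4'–O4' (back to C4'–CHO), C5'–OMe and C7''–C1''.
- Enabling feature: in the 1,4-dioxane ring fused to ring B, C8'' is bonded to ring oxygen O4' and carries the C9''H2OH arm. The array O4'–C8''–C9''–OH is what remains when a terminal C8''/C9'' oxirane is opened at C8'' by the O4' phenoxide. O4' can first sit on C4' as a formyl group, which activates the ortho carbons C3' and C5' for substitution.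
- Forward order: glycerate C3 unit plus guaiacyl Grignard reagent (C7''–C1''), reduction at C7'', SNAr on the difluoroaldehyde (O3'–C3'), then methoxide (C5'–OMe). Next come acetonide to oxirane, CHO to OCHO, and dioxane ring closure. Ring C closes last, after Br to CHO and chalcone formation with the ring A acetophenone.
- Stereochemistry: C8'' comes from the chiral pool ((S)-glycerate) and is inverted once, in the key step, to (R). C7'' (R) is set by chelation-controlled ketone reduction under 1,2-induction from C8'' and never loses its oxygen afterwards.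

Key step: step 10

Remark on locants: flavone rings A and C are unprimed and ring B is primed. The phenylpropanoid unit is double-primed (C7'' benzylic, C8'', C9'' = CH2OH). O3' and O4' are the ring B oxygens on C3' and C4'.
Assumption: Zn(BH4)2 is taken from an ethereal stock solution made beforehand from ZnCl2 and NaBH4 and counts as a reagent, not as a step.

**Step 1**
Reactants: 1 methyl (S)-2,2-dimethyl-1,3-dioxolane-4-carboxylate
Product: 2 (S)-N-methoxy-N,2,2-trimethyl-1,3-dioxolane-4-carboxamide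
Conditions: MeNH(OMe)·HCl, iPrMgCl, THF, −20 → 0 °C
Reagents that add atoms: N,O-dimethylhydroxylamine hydrochloride, CNOC.Cl
Why: Weinreb amide formation, in which the chloromagnesium amide made in the flask acylates on the ester faster than it can enolise it at this temperature, so the C8'' stereocentre is carried over unchanged.

**Step 2**
Reactants: 3 4-bromo-2-methoxyphenol
Product: 4 1-(benzyloxy)-4-bromo-2-methoxybenzene
Conditions: BnBr, K2CO3, DMF, rt
Reagents that add atoms: benzyl bromide, BrCc1ccccc1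
Why: Williamson ether synthesis on the only acidic OH gives a benzyl ether that tolerates the Grignard, hydride, base, peracid and organolithium steps and leaves in the final hydrogenolysis.

**Step 3**
Reactants: 4 1-(benzyloxy)-4-bromo-2-methoxybenzene; 2 (S)-N-methoxy-N,2,2-trimethyl-1,3-dioxolane-4-carboxamide
Product: 6 [4-(benzyloxy)-3-methoxyphenyl][(4S)-2,2-dimethyl-1,3-dioxolan-4-yl]methanone, via aryl Grignard reagent 5 (not isolated)
Conditions: Mg, cat. I2, THF, reflux; then 2, THF, 0 °C; aq NH4Cl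
Reagents that add atoms: magnesium, [Mg] (ends in intermediate 5, not in 6)
Why: Weinreb ketone synthesis, in which the magnesium-chelated tetrahedral adduct collapses only on work-up, so the C1''–C7'' bond forms without over-addition and without base-induced epimerisation at C8''.

**Step 4**
Reactants: 6 [4-(benzyloxy)-3-methoxyphenyl][(4S)-2,2-dimethyl-1,3-dioxolan-4-yl]methanone
Product: 7 (R)-[4-(benzyloxy)-3-methoxyphenyl][(4S)-2,2-dimethyl-1,3-dioxolan-4-yl]methanol (anti, 7''R,8''S)
Conditions: Zn(BH4)2, Et2O, −78 → −20 °C; aq NH4Cl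
Reagents that add atoms: none
Why: Chelation-controlled (Cram chelate) hydride reduction, in which zinc ties the ketone oxygen to the α-oxygen of the dioxolane and hydride arrives from the face bearing the C8'' hydrogen, so the anti (7''R,8''S) alcohol should predominate and any syn epimer can be removed by chromatography.

**Step 5**
Reactants: 7 (R)-[4-(benzyloxy)-3-methoxyphenyl][(4S)-2,2-dimethyl-1,3-dioxolan-4-yl]methanol; 8 4-bromo-2,6-difluorobenzaldehyde
Product: 9 2-{(R)-[4-(benzyloxy)-3-methoxyphenyl][(4S)-2,2-dimethyl-1,3-dioxolan-4-yl]methoxy}-4-bromo-6-fluorobenzaldehyde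
Conditions: NaH added in portions to 7 and 8 (slight excess), THF, 0 °C → rt
Reagents that add atoms: none
Why: Nucleophilic aromatic substitution by addition–elimination, in which the hindered alkoxide meets the ring at its most electrophilic stage (formyl plus two fluorines), fluoride is by far the best nucleofuge present, the first alkoxy group slows a second attack, and C7'' keeps its configuration because only its O–H bond is broken.

**Step 6**
Reactants: 9 2-{(R)-[4-(benzyloxy)-3-methoxyphenyl][(4S)-2,2-dimethyl-1,3-dioxolan-4-yl]methoxy}-4-bromo-6-fluorobenzaldehyde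
Product: 10 2-{(R)-[4-(benzyloxy)-3-methoxyphenyl][(4S)-2,2-dimethyl-1,3-dioxolan-4-yl]methoxy}-4-bromo-6-methoxybenzaldehyde
Conditions: NaOMe, MeOH–THF, 60 °C
Reagents that add atoms: sodium methoxide, [Na+].[O-]C
Why: Second SNAr ortho to the formyl group, in which small methoxide in excess displaces the remaining fluoride on the now less activated ring, while bromide para to the aldehyde and the ortho alkoxy group are much poorer leaving groups in addition–elimination.

**Step 7**
Reactants: 10 2-{(R)-[4-(benzyloxy)-3-methoxyphenyl][(4S)-2,2-dimethyl-1,3-dioxolan-4-yl]methoxy}-4-bromo-6-methoxybenzaldehyde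
Product: 11 2-{(1R,2S)-1-[4-(benzyloxy)-3-methoxyphenyl]-2,3-dihydroxypropoxy}-4-bromo-6-methoxybenzaldehyde
Conditions: AcOH–H2O (4:1), 40 °C
Reagents that add atoms: none
Why: Acid-catalysed acetal hydrolysis of a terminal acetonide proceeds in warm aqueous acetic acid, a medium too weak to ionise the C7''–O3' benzylic aryl ether or to cleave the benzyl ether.

**Step 8**
Reactants: 11 2-{(1R,2S)-1-[4-(benzyloxy)-3-methoxyphenyl]-2,3-dihydroxypropoxy}-4-bromo-6-methoxybenzaldehyde
Product: 13 2-{(R)-[4-(benzyloxy)-3-methoxyphenyl][(2S)-oxiran-2-yl]methoxy}-4-bromo-6-methoxybenzaldehyde, via primary tosylate 12 (not isolated)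
Conditions: TsCl, Et3N, cat. Bu2SnO, CH2Cl2, 0 °C → rt; then K2CO3, MeOH, 0 °C → rt
Reagents that add atoms: p-toluenesulfonyl chloride, Cc1ccc(cc1)S(=O)(=O)Cl (ends in intermediate 12, not in 13)
Why: Tin-acetal-catalysed regioselective sulfonylation puts the tosyl group on the primary C9'' hydroxyl, and the C8'' alkoxide then closes the oxirane by 3-exo-tet Williamson displacement at C9'', so no bond to C8'' is broken and its (S) configuration stays.

**Step 9**
Reactants: 13 2-{(R)-[4-(benzyloxy)-3-methoxyphenyl][(2S)-oxiran-2-yl]methoxy}-4-bromo-6-methoxybenzaldehyde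
Product: 14 2-{(R)-[4-(benzyloxy)-3-methoxyphenyl][(2S)-oxiran-2-yl]methoxy}-4-bromo-6-methoxyphenyl formate
Conditions: mCPBA, CH2Cl2, 0 °C → rt
Reagents that add atoms: 3-chloroperoxybenzoic acid, O=C(OO)c1cccc(Cl)c1
Why: Baeyer–Villiger (Dakin-type) oxidation of an aldehyde flanked by two ortho alkoxy groups goes by aryl migration in the Criegee adduct and turns C4'–CHO into C4'–O–CHO, while oxirane, aryl bromide and benzyl ether are inert to the peracid at this temperature.

**Step 10**
Reactants: 14 2-{(R)-[4-(benzyloxy)-3-methoxyphenyl][(2S)-oxiran-2-yl]methoxy}-4-bromo-6-methoxyphenyl formate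
Product: 16 [(2R,3R)-3-[4-(benzyloxy)-3-methoxyphenyl]-6-bromo-8-methoxy-2,3-dihydro-1,4-benzodioxin-2-yl]methanol, via epoxy phenol 15 (not isolated)
Conditions: K2CO3, MeOH, 0 °C → rt
Reagents that add atoms: none
Why: Methoxide present in K2CO3/MeOH transesterifies the aryl formate of 14 to methyl formate and the O4' phenoxide of 15, which attacks the internal oxirane carbon C8'' from the side opposite its C–O bond and releases the oxirane oxygen on C9'' as the primary alkoxide, protonated by the solvent. The closest known reaction type is the base-induced cyclisation of 2-(oxiranylmethoxy)phenols (catechol glycidyl ethers) to 2-hydroxymethyl-1,4-benzodioxanes. The single ring formed, the 1,4-dioxane ring O4'–C4'–C3'–O3'–C7''–C8'', closes in the 6-exo-tet mode. The only stereocentre that changes is C8'', whose (R) configuration follows from SN2 inversion of the (S) oxirane carbon inherited from 1, whereas C7'' stays (R) because none of its bonds is touched, so the erythro ether becomes the trans-2,3-disubstituted dioxane with both large groups pseudo-equatorial. The step needs attack at C8'' rather than at C9'' (7-endo, benzodioxepine) and needs the phenoxide to outrun external methoxide. The short O3'–C7''–C8'' tether lines the phenoxide up with the C8''–O antibonding orbital only in the six-membered transition state, and the low methoxide concentration at ambient temperature leaves the intramolecular nucleophile without a serious competitor.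

**Step 11**
Reactants: 16 [(2R,3R)-3-[4-(benzyloxy)-3-methoxyphenyl]-6-bromo-8-methoxy-2,3-dihydro-1,4-benzodioxin-2-yl]methanol
Product: 17 {[(2R,3R)-3-[4-(benzyloxy)-3-methoxyphenyl]-6-bromo-8-methoxy-2,3-dihydro-1,4-benzodioxin-2-yl]methoxy}triisopropylsilane
Conditions: TIPSCl, imidazole, DMF, rt
Reagents that add atoms: chlorotriisopropylsilane, CC(C)[Si](Cl)(C(C)C)C(C)C
Why: Standard silyl ether formation on the single free primary hydroxyl, the triisopropylsilyl group being chosen because it withstands n-BuLi, ethanolic KOH and hot I2/DMSO.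

**Step 12**
Reactants: 17 {[(2R,3R)-3-[4-(benzyloxy)-3-methoxyphenyl]-6-bromo-8-methoxy-2,3-dihydro-1,4-benzodioxin-2-yl]methoxy}triisopropylsilane
Product: 19 (2R,3R)-3-[4-(benzyloxy)-3-methoxyphenyl]-8-methoxy-2-{[(triisopropylsilyl)oxy]methyl}-2,3-dihydro-1,4-benzodioxine-6-carbaldehyde, via aryllithium 18 (not isolated)
Conditions: n-BuLi, THF, −78 °C; then DMF, −78 → 0 °C; aq NH4Cl
Reagents that add atoms: n-butyllithium, [Li]CCCC (lithium ends in intermediate 18, not in 19); N,N-dimethylformamide, CN(C)C=O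
Why: Bromine–lithium exchange followed by formylation with DMF (Bouveault-type aldehyde synthesis) is faster at −78 °C than any benzylic deprotonation and places the future C2 of the flavone on C1'.

**Step 13**
Reactants: 20 2',4',6'-trihydroxyacetophenone
Product: 21 1-[2,4-bis(benzyloxy)-6-hydroxyphenyl]ethanone
Conditions: BnBr (2 equiv), K2CO3, DMF, 60 °C
Reagents that add atoms: benzyl bromide, BrCc1ccccc1
Why: Regioselective Williamson etherification, in which a hydroxyl hydrogen-bonded to the acetyl carbonyl is the least nucleophilic, so two equivalents of BnBr alkylate the para and one ortho oxygen and leave the chelated OH needed for ring C.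

**Step 14**
Reactants: 19 (2R,3R)-3-[4-(benzyloxy)-3-methoxyphenyl]-8-methoxy-2-{[(triisopropylsilyl)oxy]methyl}-2,3-dihydro-1,4-benzodioxine-6-carbaldehyde; 21 1-[2,4-bis(benzyloxy)-6-hydroxyphenyl]ethanone
Product: 22 (E)-1-[2,4-bis(benzyloxy)-6-hydroxyphenyl]-3-{(2R,3R)-3-[4-(benzyloxy)-3-methoxyphenyl]-8-methoxy-2-{[(triisopropylsilyl)oxy]methyl}-2,3-dihydro-1,4-benzodioxin-6-yl}prop-2-en-1-one
Conditions: KOH, EtOH–THF, rt
Reagents that add atoms: none
Why: Claisen–Schmidt condensation (crossed aldol with E1cB dehydration) between a non-enolisable aldehyde and the methyl ketone forms the C2–C3 bond as the (E)-2'-hydroxychalcone, and neither stereocentre bears a hydrogen acidic enough to be disturbed.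

**Step 15**
Reactants: 22 (E)-2'-hydroxychalcone of step 14
Product: 23 5,7-bis(benzyloxy)-2-{(2R,3R)-3-[4-(benzyloxy)-3-methoxyphenyl]-8-methoxy-2-{[(triisopropylsilyl)oxy]methyl}-2,3-dihydro-1,4-benzodioxin-6-yl}-4H-chromen-4-one
Conditions: I2 (10 mol %), DMSO, 125 °C
Reagents that add atoms: none
Why: Iodine-catalysed oxidative cyclisation of a 2'-hydroxychalcone in DMSO (6-endo-trig oxa-Michael closure of ring C, α-iodination, loss of HI, re-oxidation of HI by DMSO) is the standard flavone synthesis and forms the O1–C2 bond.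

**Step 16**
Reactants: 23 silyl-protected tribenzyl flavone of step 15
Product: 24 5,7-bis(benzyloxy)-2-{(2R,3R)-3-[4-(benzyloxy)-3-methoxyphenyl]-2-(hydroxymethyl)-8-methoxy-2,3-dihydro-1,4-benzodioxin-6-yl}-4H-chromen-4-one
Conditions: TBAF, THF, 0 °C → rt
Reagents that add atoms: none
Why: Fluoride-induced desilylation is driven by the strong Si–F bond and touches neither the benzyl ethers nor the flavone.

**Step 17**
Reactants: 24 tribenzyl flavone alcohol of step 16
Product: 25 5'-methoxyhydnocarpin, 5,7-dihydroxy-2-[(2R,3R)-3-(4-hydroxy-3-methoxyphenyl)-2-(hydroxymethyl)-8-methoxy-2,3-dihydro-1,4-benzodioxin-6-yl]-4H-chromen-4-one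
Conditions: H2 (1 atm), 10% Pd/C, THF–MeOH, rt
Reagents that add atoms: none
Why: Catalytic hydrogenolysis cleaves the three unhindered primary benzyl aryl ethers much faster than it attacks the hindered endocyclic secondary C7''–O3' bond or the conjugated C2=C3 bond, so stopping after uptake of three equivalents of H2 should give 25 with both stereocentres intact.

**Compound list**
1 | methyl (S)-2,2-dimethyl-1,3-dioxolane-4-carboxylate | COC(=O)[C@@H]1COC(C)(C)O1 | starting material
2 | (S)-N-methoxy-N,2,2-trimethyl-1,3-dioxolane-4-carboxamide | CON(C)C(=O)[C@@H]1COC(C)(C)O1 | intermediate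
3 | 4-bromo-2-methoxyphenol | COc1cc(Br)ccc1O | starting material
4 | 1-(benzyloxy)-4-bromo-2-methoxybenzene | COc1cc(Br)ccc1OCc1ccccc1 | intermediate
5 | [4-(benzyloxy)-3-methoxyphenyl]magnesium bromide | COc1cc([Mg]Br)ccc1OCc1ccccc1 | intermediate
6 | [4-(benzyloxy)-3-methoxyphenyl][(4S)-2,2-dimethyl-1,3-dioxolan-4-yl]methanone | COc1cc(C(=O)[C@@H]2COC(C)(C)O2)ccc1OCc1ccccc1 | intermediate
7 | (R)-[4-(benzyloxy)-3-methoxyphenyl][(4S)-2,2-dimethyl-1,3-dioxolan-4-yl]methanol | COc1cc([C@@H](O)[C@@H]2COC(C)(C)O2)ccc1OCc1ccccc1 | intermediate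
8 | 4-bromo-2,6-difluorobenzaldehyde | O=Cc1c(F)cc(Br)cc1F | starting material
9 | 2-{(R)-[4-(benzyloxy)-3-methoxyphenyl][(4S)-2,2-dimethyl-1,3-dioxolan-4-yl]methoxy}-4-bromo-6-fluorobenzaldehyde | COc1cc([C@H]([C@@H]2COC(C)(C)O2)Oc3cc(Br)cc(F)c3C=O)ccc1OCc1ccccc1 | intermediate
10 | 2-{(R)-[4-(benzyloxy)-3-methoxyphenyl][(4S)-2,2-dimethyl-1,3-dioxolan-4-yl]methoxy}-4-bromo-6-methoxybenzaldehyde | COc1cc([C@H]([C@@H]2COC(C)(C)O2)Oc3cc(Br)cc(OC)c3C=O)ccc1OCc1ccccc1 | intermediate
11 | 2-{(1R,2S)-1-[4-(benzyloxy)-3-methoxyphenyl]-2,3-dihydroxypropoxy}-4-bromo-6-methoxybenzaldehyde | COc1cc([C@H]([C@@H](O)CO)Oc2cc(Br)cc(OC)c2C=O)ccc1OCc1ccccc1 | intermediate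
12 | (2S,3R)-3-[4-(benzyloxy)-3-methoxyphenyl]-3-(5-bromo-2-formyl-3-methoxyphenoxy)-2-hydroxypropyl 4-methylbenzenesulfonate | COc1cc([C@H]([C@@H](O)COS(=O)(=O)c2ccc(C)cc2)Oc3cc(Br)cc(OC)c3C=O)ccc1OCc1ccccc1 | intermediate
13 | 2-{(R)-[4-(benzyloxy)-3-methoxyphenyl][(2S)-oxiran-2-yl]methoxy}-4-bromo-6-methoxybenzaldehyde | COc1cc([C@H]([C@@H]2CO2)Oc3cc(Br)cc(OC)c3C=O)ccc1OCc1ccccc1 | intermediate
14 | 2-{(R)-[4-(benzyloxy)-3-methoxyphenyl][(2S)-oxiran-2-yl]methoxy}-4-bromo-6-methoxyphenyl formate | COc1cc([C@H]([C@@H]2CO2)Oc3cc(Br)cc(OC)c3OC=O)ccc1OCc1ccccc1 | intermediate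
15 | 2-{(R)-[4-(benzyloxy)-3-methoxyphenyl][(2S)-oxiran-2-yl]methoxy}-4-bromo-6-methoxyphenol | COc1cc([C@H]([C@@H]2CO2)Oc3cc(Br)cc(OC)c3O)ccc1OCc1ccccc1 | intermediate
16 | [(2R,3R)-3-[4-(benzyloxy)-3-methoxyphenyl]-6-bromo-8-methoxy-2,3-dihydro-1,4-benzodioxin-2-yl]methanol | COc1cc([C@H]2Oc3cc(Br)cc(OC)c3O[C@@H]2CO)ccc1OCc1ccccc1 | intermediate
17 | {[(2R,3R)-3-[4-(benzyloxy)-3-methoxyphenyl]-6-bromo-8-methoxy-2,3-dihydro-1,4-benzodioxin-2-yl]methoxy}triisopropylsilane | COc1cc([C@H]2Oc3cc(Br)cc(OC)c3O[C@@H]2CO[Si](C(C)C)(C(C)C)C(C)C)ccc1OCc1ccccc1 | intermediate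
18 | 6-lithio analogue of 17 (lithium in place of bromine on C1') | COc1cc([C@H]2Oc3cc([Li])cc(OC)c3O[C@@H]2CO[Si](C(C)C)(C(C)C)C(C)C)ccc1OCc1ccccc1 | intermediate
19 | (2R,3R)-3-[4-(benzyloxy)-3-methoxyphenyl]-8-methoxy-2-{[(triisopropylsilyl)oxy]methyl}-2,3-dihydro-1,4-benzodioxine-6-carbaldehyde | COc1cc([C@H]2Oc3cc(C=O)cc(OC)c3O[C@@H]2CO[Si](C(C)C)(C(C)C)C(C)C)ccc1OCc1ccccc1 | intermediate
20 | 2',4',6'-trihydroxyacetophenone | CC(=O)c1c(O)cc(O)cc1O | starting material
21 | 1-[2,4-bis(benzyloxy)-6-hydroxyphenyl]ethanone | CC(=O)c1c(O)cc(OCc2ccccc2)cc1OCc1ccccc1 | intermediate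
22 | (E)-1-[2,4-bis(benzyloxy)-6-hydroxyphenyl]-3-{(2R,3R)-3-[4-(benzyloxy)-3-methoxyphenyl]-8-methoxy-2-{[(triisopropylsilyl)oxy]methyl}-2,3-dihydro-1,4-benzodioxin-6-yl}prop-2-en-1-one | COc1cc([C@H]2Oc3cc(/C=C/C(=O)c4c(O)cc(OCc5ccccc5)cc4OCc6ccccc6)cc(OC)c3O[C@@H]2CO[Si](C(C)C)(C(C)C)C(C)C)ccc1OCc1ccccc1 | intermediate
23 | 5,7-bis(benzyloxy)-2-{(2R,3R)-3-[4-(benzyloxy)-3-methoxyphenyl]-8-methoxy-2-{[(triisopropylsilyl)oxy]methyl}-2,3-dihydro-1,4-benzodioxin-6-yl}-4H-chromen-4-one | COc1cc([C@H]2Oc3cc(-c4cc(=O)c5c(OCc6ccccc6)cc(OCc6ccccc6)cc5o4)cc(OC)c3O[C@@H]2CO[Si](C(C)C)(C(C)C)C(C)C)ccc1OCc1ccccc1 | intermediate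
24 | 5,7-bis(benzyloxy)-2-{(2R,3R)-3-[4-(benzyloxy)-3-methoxyphenyl]-2-(hydroxymethyl)-8-methoxy-2,3-dihydro-1,4-benzodioxin-6-yl}-4H-chromen-4-one | COc1cc([C@H]2Oc3cc(-c4cc(=O)c5c(OCc6ccccc6)cc(OCc6ccccc6)cc5o4)cc(OC)c3O[C@@H]2CO)ccc1OCc1ccccc1 | intermediate
25 | 5'-methoxyhydnocarpin, (7''R,8''R) | COc1cc([C@H]2Oc3cc(-c4cc(=O)c5c(O)cc(O)cc5o4)cc(OC)c3O[C@@H]2CO)ccc1O | target

**Totals**
Total step count: 17.
Longest linear sequence: 15 steps (steps 1, 3–12 and 14–17, from 1 to 25). The branch from 3 through step 2 is equally long.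

**Steps most likely to fail**

Step 4, poor facial selectivity. The acetonide oxygen is a weak ligand for zinc, so open-chain (Felkin–Anh) delivery of hydride may compete with the chelate and erode the anti preference.

Step 5, redox and over-substitution side reactions. Hydride may transfer from the secondary benzylic alkoxide to the very electrophilic aldehyde (Meerwein–Ponndorf–Verley/Oppenauer-type exchange). The alkoxide may also be trapped as a hemiacetal, or attack a second time.
- The fallback replaces the formyl activator by a nitrile, which cannot accept hydride from an alkoxide.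
- It sets out from 7, which reacts with 4-bromo-2,6-difluorobenzonitrile (NaH, THF) to give 2-{(R)-[4-(benzyloxy)-3-methoxyphenyl][(4S)-2,2-dimethyl-1,3-dioxolan-4-yl]methoxy}-4-bromo-6-fluorobenzonitrile F1.
- NaOMe in MeOH converts F1 into the corresponding 6-methoxybenzonitrile F2.
- iBu2AlH in toluene at −78 °C, followed by mild aqueous hydrolysis of the aldimine, returns to the route at 10.

Step 10, loss of site selectivity through slow closure. Attack at the hindered internal oxirane carbon may be slow enough for methoxide to open the oxirane at C9'', or for the phenoxide to attack C9''.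
- The fallback forms the same O4'–C8'' bond in the same 6-exo-tet mode with inversion, but on an acyclic C8'' sulfonate in which C9'' is no longer electrophilic.
- It sets out from 11. TIPSCl/imidazole silylates the primary hydroxyl to give the C9'' triisopropylsilyl ether F3.
- MsCl/Et3N gives the C8'' methanesulfonate F4, and mCPBA gives the aryl formate F5.
- K2CO3 in MeOH releases the phenol mesylate F6, which cyclises in the flask by intramolecular SN2 displacement.
- The route is rejoined at 17, so step 11 is no longer needed.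

**Further compounds**
F1 | step 5 | 2-{(R)-[4-(benzyloxy)-3-methoxyphenyl][(4S)-2,2-dimethyl-1,3-dioxolan-4-yl]methoxy}-4-bromo-6-fluorobenzonitrile | COc1cc([C@H]([C@@H]2COC(C)(C)O2)Oc3cc(Br)cc(F)c3C#N)ccc1OCc1ccccc1
F2 | step 5 | 2-{(R)-[4-(benzyloxy)-3-methoxyphenyl][(4S)-2,2-dimethyl-1,3-dioxolan-4-yl]methoxy}-4-bromo-6-methoxybenzonitrile | COc1cc([C@H]([C@@H]2COC(C)(C)O2)Oc3cc(Br)cc(OC)c3C#N)ccc1OCc1ccccc1
F3 | step 10 | 2-{(1R,2S)-1-[4-(benzyloxy)-3-methoxyphenyl]-2-hydroxy-3-[(triisopropylsilyl)oxy]propoxy}-4-bromo-6-methoxybenzaldehyde | COc1cc([C@H]([C@@H](O)CO[Si](C(C)C)(C(C)C)C(C)C)Oc2cc(Br)cc(OC)c2C=O)ccc1OCc1ccccc1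
F4 | step 10 | (1R,2S)-1-[4-(benzyloxy)-3-methoxyphenyl]-1-(5-bromo-2-formyl-3-methoxyphenoxy)-3-[(triisopropylsilyl)oxy]propan-2-yl methanesulfonate | COc1cc([C@H]([C@@H](OS(C)(=O)=O)CO[Si](C(C)C)(C(C)C)C(C)C)Oc2cc(Br)cc(OC)c2C=O)ccc1OCc1ccccc1
F5 | step 10 | (1R,2S)-1-[4-(benzyloxy)-3-methoxyphenyl]-1-[5-bromo-2-(formyloxy)-3-methoxyphenoxy]-3-[(triisopropylsilyl)oxy]propan-2-yl methanesulfonate | COc1cc([C@H]([C@@H](OS(C)(=O)=O)CO[Si](C(C)C)(C(C)C)C(C)C)Oc2cc(Br)cc(OC)c2OC=O)ccc1OCc1ccccc1
F6 | step 10 | (1R,2S)-1-[4-(benzyloxy)-3-methoxyphenyl]-1-(5-bromo-2-hydroxy-3-methoxyphenoxy)-3-[(triisopropylsilyl)oxy]propan-2-yl methanesulfonate | COc1cc([C@H]([C@@H](OS(C)(=O)=O)CO[Si](C(C)C)(C(C)C)C(C)C)Oc2cc(Br)cc(OC)c2O)ccc1OCc1ccccc1
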